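**Retrosynthetic overview**
1. Target 17 ⇒ hydroxy carbonate 14: the C7–C8 bond and the lactone C12–O bond are made together, last, by an intramolecular iridium-catalysed 2-(methoxycarbonyl)allylation of the C8 primary alcohol. This closes ring B and the methylene lactone.
2. 14 ⇒ oxepane 8 + acrylate carbonate 12 (cross-metathesis, C7=C11) + isovaleric anhydride (C9 ester).
3. Key disconnection: the C10–O bond of the 5,10-oxygen bridge. Oxepane 8 comes from epoxy alcohol 7 by 7-exo epoxide opening with inversion at C10, which forms ring A, sets the quaternary centre and releases the C9 hydroxyl.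
4. 7 ⇒ geraniol: C5 by SeO2 oxidation of the E-methyl, C4 by asymmetric hydrogenation, C5–C6 by iridium-catalysed allylation, the 9,10-epoxide by Shi epoxidation.
5. Ring order: oxepane ring A (C–O bond) first, then ring B and the γ-lactone in one step.

Locants (germacrane numbering): C10 = quaternary C(CH3)–O, C9 = CH–O-isovaleryl, C8 = lactone CH–O, C7 = CH bearing C11, C6 = CH2, C5 = ether CH, C4 = CH–CH3, C3–C1 = (CH2)3, C11=C13 = exocyclic methylene, C12 = lactone carbonyl. The target is (4S,5R,7R,8R,9S,10R).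

Assumption: the catalyst antipodes named (BINAP, SEGPHOS, fructose-derived ketone) are those expected from the accepted facial models and were assigned by analogy, not from a matching precedent; each is confirmed on first use and replaced by its mirror image if the sense is reversed.

**Step 1**
Reactants: 1 geraniol
Product: 2 (2E)-1-[(tert-butyldimethylsilyl)oxy]-3,7-dimethylocta-2,6-diene
Conditions: TBSCl, imidazole, CH2Cl2, 0 °C to rt
Reagents that add atoms: tert-butyldimethylsilyl chloride, CC(C)(C)[Si](C)(C)Cl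
Why: Imidazole-assisted silylation masks the future C8 hydroxyl so that only the allylic alcohol made in step 2 can direct the hydrogenation in step 3, and no stereocentre is formed.

**Step 2**
Reactants: 2
Product: 3 (2E,6E)-8-[(tert-butyldimethylsilyl)oxy]-2,6-dimethylocta-2,6-dien-1-ol
Conditions: SeO2 (10 mol%), t-BuOOH (3 equiv), salicylic acid (10 mol%), CH2Cl2, rt
Reagents that add atoms: tert-butyl hydroperoxide, CC(C)(C)OO
Why: Sharpless selenium dioxide allylic oxidation (ene reaction then [2,3]-sigmatropic shift) hydroxylates the E-methyl of the electron-rich terminal alkene selectively to give the (E)-allylic alcohol (future C5), with no stereocentre formed.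

**Step 3**
Reactants: 3
Product: 4 (2S,6E)-8-[(tert-butyldimethylsilyl)oxy]-2,6-dimethyloct-6-en-1-ol
Conditions: Ru(OAc)2[(S)-BINAP] (1 mol%), H2 (60 atm), MeOH, 25 °C
Reagents that add atoms: none
Why: Noyori hydroxyl-directed asymmetric hydrogenation reduces only the alkene of the free allylic alcohol and sets the C4 methyl stereocentre (S) under catalyst control, while the silyl-protected allylic alkene is left alone.

**Step 4**
Reactants: 4; 5 allyl acetate
Product: 6 (4R,5S,9E)-11-[(tert-butyldimethylsilyl)oxy]-5,9-dimethylundeca-1,9-dien-4-ol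
Conditions: [Ir(cod)Cl]2 (2.5 mol%), (R)-SEGPHOS (5 mol%), 4-chloro-3-nitrobenzoic acid (10 mol%), Cs2CO3 (20 mol%), THF, 100 °C
Reagents that add atoms: none
Why: Krische transfer-hydrogenative carbonyl allylation from the alcohol oxidation level allylates the transient aldehyde through a closed chair on the ligand-selected face, setting C5 (R) anti to the C4 methyl without epimerizing C4.

**Step 5**
Reactants: 6
Product: 8 (1S)-2-[(tert-butyldimethylsilyl)oxy]-1-[(2R,6S,7R)-2,6-dimethyl-7-(prop-2-en-1-yl)oxepan-2-yl]ethan-1-ol, via epoxy alcohol 7 (not isolated)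
Conditions: 1,2:4,5-di-O-isopropylidene-β-L-erythro-2,3-hexodiulo-2,6-pyranose (L-fructose-derived Shi ketone, 30 mol%), KHSO5 (as 2KHSO5·KHSO4·K2SO4), K2CO3, Bu4NHSO4, MeCN–CH2(OMe)2–aq. Na2B4O7 (pH 10.5), 0 °C; extract; then CSA (10 mol%), CH2Cl2, 0 °C
Reagents that add atoms: potassium peroxymonosulfate, [K+].[O-]S(=O)(=O)OO
Why: Shi asymmetric epoxidation (dioxirane, spiro transition state) converts only the trisubstituted alkene into the (9S,10S)-epoxide, and acid-catalysed intramolecular etherification (7-exo opening by the C5 hydroxyl at the tertiary carbon with inversion) then forms the C10–O bond and ring A, setting C10 (R) and leaving C9 (S) as the free alcohol.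

**Step 6**
Reactants: 8; 9 3-methylbutanoic anhydride
Product: 10 (1S)-2-[(tert-butyldimethylsilyl)oxy]-1-[(2R,6S,7R)-2,6-dimethyl-7-(prop-2-en-1-yl)oxepan-2-yl]ethyl 3-methylbutanoate
Conditions: DMAP (0.5 equiv), Et3N, CH2Cl2, rt
Reagents that add atoms: none
Why: DMAP-catalysed acyl transfer esterifies the only free hydroxyl (C9) with retention, and this ester is the one present in the target.

**Step 7**
Reactants: 11 methyl 2-(hydroxymethyl)prop-2-enoate
Product: 12 methyl 2-{[(tert-butoxycarbonyl)oxy]methyl}prop-2-enoate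
Conditions: Boc2O, DMAP (5 mol%), CH2Cl2, 0 °C to rt
Reagents that add atoms: di-tert-butyl dicarbonate, CC(C)(C)OC(=O)OC(=O)OC(C)(C)C
Why: O-acylation with the dicarbonate turns the allylic alcohol into an ionizable tert-butyl carbonate (a Morita–Baylis–Hillman-type carbonate), with no stereocentre formed.

**Step 8**
Reactants: 10; 12
Product: 13 methyl (2E)-2-{[(tert-butoxycarbonyl)oxy]methyl}-4-[(2R,3S,7R)-7-{(1S)-2-[(tert-butyldimethylsilyl)oxy]-1-[(3-methylbutanoyl)oxy]ethyl}-3,7-dimethyloxepan-2-yl]but-2-enoate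
Conditions: second-generation Hoveyda–Grubbs catalyst, RuCl2(H2IMes)(=CH-C6H4-2-OiPr) (10 mol%), 12 (4 equiv), CH2Cl2, 40 °C
Reagents that add atoms: none
Why: Olefin cross-metathesis between the terminal alkene and the slowly homodimerizing 1,1-disubstituted acrylate gives the trisubstituted enoate with the chain trans to the ester, and this geometry need not be pure because the next C–C bond forms through a π-allyl.

**Step 9**
Reactants: 13
Product: 14 methyl (2E)-2-{[(tert-butoxycarbonyl)oxy]methyl}-4-[(2R,3S,7R)-7-{(1S)-2-hydroxy-1-[(3-methylbutanoyl)oxy]ethyl}-3,7-dimethyloxepan-2-yl]but-2-enoate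
Conditions: HF·pyridine, pyridine, THF, 0 °C to rt
Reagents that add atoms: none
Why: Buffered fluoride desilylation frees the C8 primary alcohol under mildly acidic conditions that avoid acyl migration and keep the allylic carbonate, with no stereocentre touched.

**Step 10**
Reactants: 14
Product: 17 (4S,5R,7R,8R,9S,10R)-5,10-epoxy-9-[(3-methylbutanoyl)oxy]germacr-11(13)-en-12,8-olide (target), via aldehyde 15 (not isolated), via hydroxy ester 16 (not isolated)
Conditions: [Ir(cod)Cl]2 (5 mol%), (R)-SEGPHOS (10 mol%), 4-cyano-3-nitrobenzoic acid (10 mol%), K3PO4 (20 mol%), THF (0.005 M), 70 °C; then PPTS (10 mol%), rt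
Reagents that add atoms: none
Why: Proposed new method: an intramolecular, redox-neutral iridium-catalysed 2-(methoxycarbonyl)allylation of a primary alcohol by its own tethered γ-substituted allylic carbonate (hydrogen auto-transfer), in which the cyclometalated iridium C,O-benzoate ionizes the carbonate (loss of CO2 and tert-butoxide) to a 2-(methoxycarbonyl)allyl complex, the C8 alkoxide undergoes β-hydride elimination to aldehyde 15, and the σ-allyl bound at C13 with C6 trans to the metal adds through C7 to the aldehyde in a closed chair with C9 and C6 both equatorial, so that ring B closes with H7 and H8 trans while SEGPHOS selects the carbonyl face (C8 R, C7 R) and alkoxide 16 lactonizes onto the methyl ester; the closest known reaction type is the intermolecular Krische iridium-catalysed 2-(alkoxycarbonyl)allylation and anti-crotylation of primary alcohols by transfer hydrogenation.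

**Compound list**
1 | geraniol, (2E)-3,7-dimethylocta-2,6-dien-1-ol | CC(C)=CCC/C(C)=C/CO | starting material
2 | (2E)-1-[(tert-butyldimethylsilyl)oxy]-3,7-dimethylocta-2,6-diene | CC(C)=CCC/C(C)=C/CO[Si](C)(C)C(C)(C)C | intermediate
3 | (2E,6E)-8-[(tert-butyldimethylsilyl)oxy]-2,6-dimethylocta-2,6-dien-1-ol | OC/C(C)=C/CC/C(C)=C/CO[Si](C)(C)C(C)(C)C | intermediate
4 | (2S,6E)-8-[(tert-butyldimethylsilyl)oxy]-2,6-dimethyloct-6-en-1-ol | OC[C@@H](C)CCC/C(C)=C/CO[Si](C)(C)C(C)(C)C | intermediate
5 | allyl acetate (prop-2-en-1-yl acetate) | C=CCOC(C)=O | starting material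
6 | (4R,5S,9E)-11-[(tert-butyldimethylsilyl)oxy]-5,9-dimethylundeca-1,9-dien-4-ol | C=CC[C@@H](O)[C@@H](C)CCC/C(C)=C/CO[Si](C)(C)C(C)(C)C | intermediate
7 | (4R,5S)-8-[(2S,3S)-3-{[(tert-butyldimethylsilyl)oxy]methyl}-2-methyloxiran-2-yl]-5-methyloct-1-en-4-ol | C=CC[C@@H](O)[C@@H](C)CCC[C@]1(C)O[C@H]1CO[Si](C)(C)C(C)(C)C | intermediate
8 | (1S)-2-[(tert-butyldimethylsilyl)oxy]-1-[(2R,6S,7R)-2,6-dimethyl-7-(prop-2-en-1-yl)oxepan-2-yl]ethan-1-ol | C=CC[C@H]1O[C@](C)(CCC[C@@H]1C)[C@@H](O)CO[Si](C)(C)C(C)(C)C | intermediate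
9 | 3-methylbutanoic anhydride (isovaleric anhydride) | CC(C)CC(=O)OC(=O)CC(C)C | starting material
10 | (1S)-2-[(tert-butyldimethylsilyl)oxy]-1-[(2R,6S,7R)-2,6-dimethyl-7-(prop-2-en-1-yl)oxepan-2-yl]ethyl 3-methylbutanoate | C=CC[C@H]1O[C@](C)(CCC[C@@H]1C)[C@H](CO[Si](C)(C)C(C)(C)C)OC(=O)CC(C)C | intermediate
11 | methyl 2-(hydroxymethyl)prop-2-enoate | C=C(CO)C(=O)OC | starting material
12 | methyl 2-{[(tert-butoxycarbonyl)oxy]methyl}prop-2-enoate | C=C(COC(=O)OC(C)(C)C)C(=O)OC | intermediate
13 | methyl (2E)-2-{[(tert-butoxycarbonyl)oxy]methyl}-4-[(2R,3S,7R)-7-{(1S)-2-[(tert-butyldimethylsilyl)oxy]-1-[(3-methylbutanoyl)oxy]ethyl}-3,7-dimethyloxepan-2-yl]but-2-enoate | COC(=O)/C(COC(=O)OC(C)(C)C)=C/C[C@H]1O[C@](C)(CCC[C@@H]1C)[C@H](CO[Si](C)(C)C(C)(C)C)OC(=O)CC(C)C | intermediate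
14 | methyl (2E)-2-{[(tert-butoxycarbonyl)oxy]methyl}-4-[(2R,3S,7R)-7-{(1S)-2-hydroxy-1-[(3-methylbutanoyl)oxy]ethyl}-3,7-dimethyloxepan-2-yl]but-2-enoate | COC(=O)/C(COC(=O)OC(C)(C)C)=C/C[C@H]1O[C@](C)(CCC[C@@H]1C)[C@H](CO)OC(=O)CC(C)C | intermediate
15 | methyl (2E)-2-{[(tert-butoxycarbonyl)oxy]methyl}-4-[(2R,3S,7R)-3,7-dimethyl-7-{(1R)-1-[(3-methylbutanoyl)oxy]-2-oxoethyl}oxepan-2-yl]but-2-enoate | COC(=O)/C(COC(=O)OC(C)(C)C)=C/C[C@H]1O[C@](C)(CCC[C@@H]1C)[C@H](C=O)OC(=O)CC(C)C | intermediate
16 | methyl (4S,5R,7R,8R,9S,10R)-5,10-epoxy-8-hydroxy-9-[(3-methylbutanoyl)oxy]germacr-11(13)-en-12-oate (11-oxabicyclo[4.4.1]undecane core, C7 bears the 1-(methoxycarbonyl)ethenyl group) | C=C(C(=O)OC)[C@H]1C[C@H]2O[C@](C)(CCC[C@@H]2C)[C@@H](OC(=O)CC(C)C)[C@@H]1O | intermediate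
17 | (4S,5R,7R,8R,9S,10R)-5,10-epoxy-9-[(3-methylbutanoyl)oxy]germacr-11(13)-en-12,8-olide (CNP0274454.1) | C=C1C(=O)O[C@@H]2[C@@H]1C[C@H]1O[C@](C)(CCC[C@@H]1C)[C@H]2OC(=O)CC(C)C | target

**Step count**
Total step count: 10. Longest linear sequence: 9 (steps 1–6 and 8–10 from geraniol; step 7 is a one-step side branch).

**Three steps most likely to fail**

Step 10 (the proposed new reaction). Three things can go wrong:
- The allyl may react through the geometry with C6 cis to the metal-bearing carbon, which gives the cis-fused lactone.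
- The intrinsic Felkin preference of the α-acyloxy aldehyde is anti, whereas the target needs the 8,9-syn relationship, so the catalyst and the ring must override it.
- The base may shift the isovaleryl group from O9 to O8. This shift is reversible and only the isomer with the free primary alcohol can be dehydrogenated, but it slows the reaction.

The fallback uses known chemistry, sets out from 14 and comes back at 17. Dess–Martin periodinane with NaHCO3 in CH2Cl2 oxidizes 14 to aldehyde 15, which is now isolated. Pd(PPh3)4 (5 mol%) and InI (1.5 equiv) in THF at rt then convert the allylic carbonate, through the π-allylpalladium, into an allylindium (the known zerovalent-palladium/indium umpolung Barbier allylation). The allylindium adds to the aldehyde in a chair in which indium can bridge the aldehyde oxygen and the C9 ester oxygen, which favours the 8,9-syn adduct. This gives hydroxy ester 16, and PPTS closes it to 17. New compounds: none F0.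

Step 8 (cross-metathesis with a hindered 1,1-disubstituted acrylate). Conversion may be low and 10 may homodimerize. The fallback sets out from 10 and comes back at 16, and so 17.
- OsO4 (2 mol%), NaIO4 and 2,6-lutidine in dioxane–water cleave the terminal alkene to (1S)-2-[(tert-butyldimethylsilyl)oxy]-1-[(2R,6S,7R)-2,6-dimethyl-7-(2-oxoethyl)oxepan-2-yl]ethyl 3-methylbutanoate F4.
- A Morita–Baylis–Hillman reaction with methyl acrylate (DABCO, neat, rt) gives methyl 4-[(2R,3S,7R)-7-{(1S)-2-[(tert-butyldimethylsilyl)oxy]-1-[(3-methylbutanoyl)oxy]ethyl}-3,7-dimethyloxepan-2-yl]-3-hydroxy-2-methylidenebutanoate F5 as both C3 epimers.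
- Boc2O with DMAP gives methyl 3-[(tert-butoxycarbonyl)oxy]-4-[(2R,3S,7R)-7-{(1S)-2-[(tert-butyldimethylsilyl)oxy]-1-[(3-methylbutanoyl)oxy]ethyl}-3,7-dimethyloxepan-2-yl]-2-methylidenebutanoate F6.
- HF·pyridine gives methyl 3-[(tert-butoxycarbonyl)oxy]-4-[(2R,3S,7R)-7-{(1S)-2-hydroxy-1-[(3-methylbutanoyl)oxy]ethyl}-3,7-dimethyloxepan-2-yl]-2-methylidenebutanoate F7.
- Under the conditions of step 10, F7 is dehydrogenated to methyl 3-[(tert-butoxycarbonyl)oxy]-4-[(2R,3S,7R)-3,7-dimethyl-7-{(1R)-1-[(3-methylbutanoyl)oxy]-2-oxoethyl}oxepan-2-yl]-2-methylidenebutanoate F8. This branched carbonate ionizes to the same 2-(methoxycarbonyl)allyl iridium species as 14 (the C3 stereocentre is lost), so it closes to 16 and then 17.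

Step 5 (epoxidation and seven-membered etherification). Facial control on the allylic silyl ether may be incomplete, and the 7-exo closure may lose out to acid-induced silyl loss or a 1,2-shift to a ketone. The fallback sets out from 6 and comes back at 8.
- Bu4NF in THF removes the silyl group to give (2E,7S,8R)-3,7-dimethylundeca-2,10-diene-1,8-diol F1.
- Sharpless asymmetric epoxidation (Ti(OiPr)4, L-(+)-diethyl tartrate, t-BuOOH, 4 Å sieves, CH2Cl2, −20 °C), directed by the free allylic alcohol, gives (4R,5S)-8-[(2S,3S)-3-(hydroxymethyl)-2-methyloxiran-2-yl]-5-methyloct-1-en-4-ol F2.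
- Ti(OiPr)4 (1.5 equiv) at rt binds the epoxy alcohol as a chelate, and the tethered secondary hydroxyl opens the tertiary epoxide carbon with inversion (titanium-assisted regioselective opening of a 2,3-epoxy alcohol) to give (1S)-1-[(2R,6S,7R)-2,6-dimethyl-7-(prop-2-en-1-yl)oxepan-2-yl]ethane-1,2-diol F3.
- TBSCl and imidazole at −20 °C silylate only the primary hydroxyl and return 8.

**Further compounds**
F1 | step 5 | (2E,7S,8R)-3,7-dimethylundeca-2,10-diene-1,8-diol | C=CC[C@@H](O)[C@@H](C)CCC/C(C)=C/CO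
F2 | step 5 | (4R,5S)-8-[(2S,3S)-3-(hydroxymethyl)-2-methyloxiran-2-yl]-5-methyloct-1-en-4-ol | C=CC[C@@H](O)[C@@H](C)CCC[C@]1(C)O[C@H]1CO
F3 | step 5 | (1S)-1-[(2R,6S,7R)-2,6-dimethyl-7-(prop-2-en-1-yl)oxepan-2-yl]ethane-1,2-diol | C=CC[C@H]1O[C@](C)(CCC[C@@H]1C)[C@@H](O)CO
F4 | step 8 | (1S)-2-[(tert-butyldimethylsilyl)oxy]-1-[(2R,6S,7R)-2,6-dimethyl-7-(2-oxoethyl)oxepan-2-yl]ethyl 3-methylbutanoate | O=CC[C@H]1O[C@](C)(CCC[C@@H]1C)[C@H](CO[Si](C)(C)C(C)(C)C)OC(=O)CC(C)C
F5 | step 8 | methyl 4-[(2R,3S,7R)-7-{(1S)-2-[(tert-butyldimethylsilyl)oxy]-1-[(3-methylbutanoyl)oxy]ethyl}-3,7-dimethyloxepan-2-yl]-3-hydroxy-2-methylidenebutanoate (C3 epimers) | C=C(C(=O)OC)C(O)C[C@H]1O[C@](C)(CCC[C@@H]1C)[C@H](CO[Si](C)(C)C(C)(C)C)OC(=O)CC(C)C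
F6 | step 8 | methyl 3-[(tert-butoxycarbonyl)oxy]-4-[(2R,3S,7R)-7-{(1S)-2-[(tert-butyldimethylsilyl)oxy]-1-[(3-methylbutanoyl)oxy]ethyl}-3,7-dimethyloxepan-2-yl]-2-methylidenebutanoate (C3 epimers) | C=C(C(=O)OC)C(OC(=O)OC(C)(C)C)C[C@H]1O[C@](C)(CCC[C@@H]1C)[C@H](CO[Si](C)(C)C(C)(C)C)OC(=O)CC(C)C
F7 | step 8 | methyl 3-[(tert-butoxycarbonyl)oxy]-4-[(2R,3S,7R)-7-{(1S)-2-hydroxy-1-[(3-methylbutanoyl)oxy]ethyl}-3,7-dimethyloxepan-2-yl]-2-methylidenebutanoate (C3 epimers) | C=C(C(=O)OC)C(OC(=O)OC(C)(C)C)C[C@H]1O[C@](C)(CCC[C@@H]1C)[C@H](CO)OC(=O)CC(C)C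
F8 | step 8 | methyl 3-[(tert-butoxycarbonyl)oxy]-4-[(2R,3S,7R)-3,7-dimethyl-7-{(1R)-1-[(3-methylbutanoyl)oxy]-2-oxoethyl}oxepan-2-yl]-2-methylidenebutanoate (C3 epimers) | C=C(C(=O)OC)C(OC(=O)OC(C)(C)C)C[C@H]1O[C@](C)(CCC[C@@H]1C)[C@H](C=O)OC(=O)CC(C)C
F0 | step 10 | none | none
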